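C5'=C6' (E) is cut last, by cross-metathesis of a vinyl carbinol core with 3-[(3E)-4-methylhepta-3,6-dienyl]furan, itself made by a B-alkyl Suzuki coupling. Locants: lactone ring O1, C2(=O), C3, C4, C5; side chain C1' (CHOH) to C11' (CH2 on the furan).
C1'–C2' is the key cut. C2' enters as the primary radical left when a redox-active ester loses CO2, and C1' enters as an aldehyde. Divalent chromium joins these two electrophile-derived carbons by radical–polar crossover and sets C1'.
Enabling feature: C4' and C5 are homochiral (both S) copies of one unit, a carbinol carbon bearing CH3, O, one sp2-derived carbon (C5' or C1') and a CH2CH2 arm (C3'–C2' or C4–C3). The γ-lactone ring O1–C2–C3–C4–C5 is that unit with its carboxyl carbon kept; the C4'–C3'–C2' arm is the same unit after decarboxylation.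
Both partners therefore come from one acid, (4S)-4-methyl-4-(silyloxy)hex-5-enoic acid, made from (S)-linalool. One Katsuki–Sharpless epoxidation of geraniol is the only source of chirality, and C1' is relayed from C5.
Rings: the furan is bought. The γ-lactone is the only ring formed (step 8), before the key step.
Key step: step 10

Remark: (S)-linalool is made from geraniol rather than bought, because its (R)-enantiomer is the common article of commerce. Geraniol, furan-3-carbaldehyde and pent-1-en-4-yne are taken as commercial.

Step 1
Reactants: 1 geraniol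
Product: 2 (2S,3S)-2,3-epoxygeraniol
Conditions: Ti(OiPr)4 (5 mol %), L-(+)-diethyl tartrate (7 mol %), t-BuOOH (decane), 4 Å MS, CH2Cl2, −20 °C
Reagents that add atoms: tert-butyl hydroperoxide, CC(C)(C)OO
Why: Katsuki–Sharpless asymmetric epoxidation: the titanium tartrate complex binds the allylic hydroxyl, so only the 2,3-alkene is oxidised, and L-(+)-tartrate directs oxygen to the face that gives the (2S,3S)-epoxide, which sets the tertiary C–O stereocentre that later serves as both C4' and C5.

Step 2
Reactants: 2 (2S,3S)-2,3-epoxygeraniol
Product: 3 (2S,3R)-3-(iodomethyl)-2-methyl-2-(4-methylpent-3-en-1-yl)oxirane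
Conditions: PPh3, imidazole, I2, THF–MeCN, 0 °C, dark
Reagents that add atoms: iodine, [I][I]
Why: Appel-type iodination (Garegg–Samuelsson conditions) replaces the primary hydroxyl by SN2 under near-neutral conditions, so the epoxide and its two stereocentres are untouched (the descriptor of the CH carbon changes only because CH2I outranks the quaternary carbon).

Step 3
Reactants: 3 (2S,3R)-3-(iodomethyl)-2-methyl-2-(4-methylpent-3-en-1-yl)oxirane
Product: 4 (S)-linalool
Conditions: Zn dust, EtOH, 60 °C; aq NH4Cl
Reagents that add atoms: none
Why: Zinc-mediated reductive β-elimination of a 2,3-epoxy iodide: zinc inserts into the C–I bond and the neighbouring epoxide C–O bond is expelled to give the vinyl group, while the tertiary C–O bond is never broken and keeps its configuration.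

Step 4
Reactants: 4 (S)-linalool
Product: 5 (S)-linalool triethylsilyl ether
Conditions: Et3SiOTf, 2,6-lutidine, CH2Cl2, −78 to 0 °C
Reagents that add atoms: triethylsilyl trifluoromethanesulfonate, CC[Si](CC)(CC)OS(=O)(=O)C(F)(F)F
Why: Silyl triflate silylation of a hindered tertiary alcohol with a non-nucleophilic base; the ether blocks lactol and lactone formation in steps 5 to 7, and no stereocentre is touched.

Step 5
Reactants: 5 (S)-linalool triethylsilyl ether
Product: 7 (4S)-4-methyl-4-[(triethylsilyl)oxy]hex-5-enal, via secondary ozonide 6 (not isolated)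
Conditions: O3 (to the Sudan Red 7B end-point), CH2Cl2, −78 °C; then Me2S, −78 °C to rt
Reagents that add atoms: ozone, [O-][O+]=O
Why: Chemoselective ozonolysis (Criegee mechanism): the electron-rich trisubstituted alkene reacts far faster than the monosubstituted vinyl group, which is shielded by the quaternary silyloxy carbon, and the dye end-point stops the ozone feed after one equivalent.

Step 6
Reactants: 7 (4S)-4-methyl-4-[(triethylsilyl)oxy]hex-5-enal
Product: 8 (4S)-4-methyl-4-[(triethylsilyl)oxy]hex-5-enoic acid
Conditions: NaClO2, NaH2PO4, 2-methylbut-2-ene, t-BuOH–H2O, 0 °C to rt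
Reagents that add atoms: sodium chlorite, [Na+].[O-]Cl=O
Why: Pinnick oxidation turns the aldehyde into the acid at buffered pH, and 2-methylbut-2-ene traps hypochlorous acid so that the vinyl group and the silyl ether survive.

Step 7
Reactants: 8 (4S)-4-methyl-4-[(triethylsilyl)oxy]hex-5-enoic acid
Product: 9 1,3-dioxoisoindolin-2-yl (4S)-4-methyl-4-[(triethylsilyl)oxy]hex-5-enoate (fragment A)
Conditions: N-hydroxyphthalimide, DIC, DMAP (cat.), CH2Cl2, rt
Reagents that add atoms: N-hydroxyphthalimide, O=C1c2ccccc2C(=O)N1O
Why: Carbodiimide (Steglich-type) esterification with N-hydroxyphthalimide gives the redox-active ester under neutral conditions, and the silyl ether prevents lactonisation of the activated acid.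

Step 8
Reactants: 8 (4S)-4-methyl-4-[(triethylsilyl)oxy]hex-5-enoic acid
Product: 11 (5S)-5-ethenyl-5-methyloxolan-2-one, via hydroxy acid 10 (not isolated)
Conditions: HF·pyridine, pyridine, THF, 0 °C to rt
Reagents that add atoms: none
Why: Fluoride-induced desilylation followed by spontaneous 5-exo-trig lactonisation (Thorpe–Ingold acceleration): ring closure is an acyl substitution at the carboxyl carbon, so the tertiary C–O bond and its S configuration are retained.

Step 9
Reactants: 11 (5S)-5-ethenyl-5-methyloxolan-2-one
Product: 13 (2S)-2-methyl-5-oxooxolane-2-carbaldehyde (fragment B), via secondary ozonide 12 (not isolated)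
Conditions: O3, CH2Cl2, −78 °C; then Me2S, −78 °C to rt
Reagents that add atoms: ozone, [O-][O+]=O
Why: Ozonolysis of the only alkene with reductive work-up gives the aldehyde, which has no α-hydrogen and therefore cannot epimerise.

Step 10
Reactants: 9 1,3-dioxoisoindolin-2-yl (4S)-4-methyl-4-[(triethylsilyl)oxy]hex-5-enoate (fragment A); 13 (2S)-2-methyl-5-oxooxolane-2-carbaldehyde (fragment B)
Product: 15 (5S)-5-{(1R,4S)-1-hydroxy-4-methyl-4-[(triethylsilyl)oxy]hex-5-en-1-yl}-5-methyloxolan-2-one, via alkylchromium dichloride 14 (not isolated)
Conditions: CrCl2 (4 equiv), DMF–THF (1:1), 9 (1.5 equiv) added slowly, 25 °C; aq potassium sodium tartrate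
Reagents that add atoms: chromium dichloride, Cl[Cr]Cl (its atoms stay only in intermediate 14, not in 15)
Why: Decarboxylative Nozaki–Hiyama–Kishi-type alkylation (radical–polar crossover): divalent chromium transfers one electron to the phthalimide ester 9, N–O cleavage and loss of CO2 give the primary C2' radical, a second divalent chromium captures it as alkylchromium 14, and this trivalent organochromium adds to the aldehyde carbon of 13, so that two carbons that are both electrophilic in their parent acid and aldehyde are joined by reductive polarity reversal. The closest known reaction type is the chromium dichloride-mediated addition of redox-active esters (and, under cobalt catalysis, of alkyl iodides) to aldehydes, which tolerates lactones, silyl ethers and alkenes. No ring is closed, because the intermediate is a pent-4-enyl radical whose 4-exo and 5-endo closures onto the vinyl group are too slow to compete with capture by chromium. The only new stereocentre, C1', is controlled by the adjacent quaternary C5: the weakly basic acyloxy oxygen O1 and DMF-solvated chromium should form no chelate, the C5–O1 bond lies anti to the incoming carbon or to the C=O dipole (the polar Felkin–Anh and Cornforth models agree), and the alkyl group comes in past the C5 methyl group on the flank turned away from ring carbons C4 and C3, which gives 1'R. The step needs chemoselectivity for the aldehyde over the lactone, secured by the low basicity and aldehyde preference of alkylchromium reagents, and facial selectivity, secured by the ring, which puts one trajectory over its own face and leaves only the methyl flank open. C4' and C5 are spectators, and because both partners stem from the same scalemic acid, the minor enantiomer should end up mainly in separable diastereomers (Horeau-type amplification).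

Step 11
Reactants: 15 (5S)-5-{(1R,4S)-1-hydroxy-4-methyl-4-[(triethylsilyl)oxy]hex-5-en-1-yl}-5-methyloxolan-2-one
Product: 16 (5S)-5-[(1R,4S)-1,4-dihydroxy-4-methylhex-5-en-1-yl]-5-methyloxolan-2-one
Conditions: HF·pyridine, pyridine, THF, 0 °C
Reagents that add atoms: none
Why: Buffered fluoride desilylation removes the triethylsilyl group without ionising the tertiary allylic alcohol or opening the lactone.

Step 12
Reactants: 17 furan-3-carbaldehyde
Product: 18 3-ethenylfuran
Conditions: Ph3PCH3Br, KOt-Bu, Et2O, 0 °C to rt
Reagents that add atoms: methyltriphenylphosphonium bromide, C[P+](c1ccccc1)(c1ccccc1)c1ccccc1.[Br-]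
Why: Wittig methylenation of an aromatic aldehyde with the non-stabilised ylide; the volatile product is carried on as a solution.

Step 13
Reactants: 19 pent-1-en-4-yne
Product: 21 (1E)-1-iodo-2-methylpenta-1,4-diene, via alkenylalane 20 (not isolated)
Conditions: Me3Al (2 equiv), Cp2ZrCl2 (25 mol %), CH2Cl2, 0 °C to rt; then I2, THF, −30 to 0 °C
Reagents that add atoms: trimethylaluminium, C[Al](C)C; iodine, [I][I]
Why: Negishi zirconium-catalysed carboalumination adds methyl and aluminium syn and regioselectively across the terminal alkyne (the alkene is left alone), and iodinolysis with retention gives the E-iodide.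

Step 14
Reactants: 18 3-ethenylfuran; 21 (1E)-1-iodo-2-methylpenta-1,4-diene
Product: 23 3-[(3E)-4-methylhepta-3,6-dien-1-yl]furan, via B-alkylborane 22 (not isolated)
Conditions: 9-BBN-H, THF, 0 °C to rt; then 21, PdCl2(dppf) (3 mol %), 3 M aq NaOH, THF, 60 °C
Reagents that add atoms: 9-borabicyclo[3.3.1]nonane, B1C2CCCC1CCC2 (its atoms stay only in intermediate 22, not in 23)
Why: Brown hydroboration places boron on the terminal carbon of the vinylfuran, and the B-alkyl Suzuki–Miyaura coupling joins it to the alkenyl iodide with retention of the E geometry; a slight excess of 18 over 9-BBN-H leaves no borane that could attack the allyl terminus of 21.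

Step 15
Reactants: 16 (5S)-5-[(1R,4S)-1,4-dihydroxy-4-methylhex-5-en-1-yl]-5-methyloxolan-2-one; 23 3-[(3E)-4-methylhepta-3,6-dien-1-yl]furan
Product: 24 (5S)-5-[(1R,4S,5E,8E)-11-(furan-3-yl)-1,4-dihydroxy-4,8-dimethylundeca-5,8-dien-1-yl]-5-methyloxolan-2-one (target)
Conditions: 23 (3 equiv), second-generation Hoveyda–Grubbs catalyst [RuCl2(H2IMes)(=CH-C6H4-2-OiPr)] (5 mol %), 1,4-benzoquinone (10 mol %), CH2Cl2, 40 °C
Reagents that add atoms: none
Why: Olefin cross-metathesis between a slowly homodimerising free tertiary allylic alcohol and an excess of a rapidly reacting terminal alkene is selective for the cross product, the bulky carbinol carbon enforces the E geometry, and the trisubstituted alkene, the furan and the three stereocentres are not touched.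

Compound list
1 | geraniol, (2E)-3,7-dimethylocta-2,6-dien-1-ol | CC(C)=CCC/C(C)=C/CO | starting material
2 | (2S,3S)-2,3-epoxygeraniol | OC[C@@H]1O[C@@]1(C)CCC=C(C)C | intermediate
3 | (2S,3R)-3-(iodomethyl)-2-methyl-2-(4-methylpent-3-en-1-yl)oxirane | IC[C@@H]1O[C@@]1(C)CCC=C(C)C | intermediate
4 | (S)-linalool, (3S)-3,7-dimethylocta-1,6-dien-3-ol | C=C[C@@](C)(O)CCC=C(C)C | intermediate
5 | (S)-linalool triethylsilyl ether | C=C[C@@](C)(O[Si](CC)(CC)CC)CCC=C(C)C | intermediate
6 | secondary ozonide of 5 (1,2,4-trioxolane, epimers at the ring CH, not isolated) | C=C[C@@](C)(O[Si](CC)(CC)CC)CCC1OOC(C)(C)O1 | intermediate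
7 | (4S)-4-methyl-4-[(triethylsilyl)oxy]hex-5-enal | C=C[C@@](C)(O[Si](CC)(CC)CC)CCC=O | intermediate
8 | (4S)-4-methyl-4-[(triethylsilyl)oxy]hex-5-enoic acid | C=C[C@@](C)(O[Si](CC)(CC)CC)CCC(=O)O | intermediate
9 | 1,3-dioxoisoindolin-2-yl (4S)-4-methyl-4-[(triethylsilyl)oxy]hex-5-enoate (fragment A) | C=C[C@@](C)(O[Si](CC)(CC)CC)CCC(=O)ON1C(=O)c2ccccc2C1=O | intermediate
10 | (4S)-4-hydroxy-4-methylhex-5-enoic acid (not isolated) | C=C[C@@](C)(O)CCC(=O)O | intermediate
11 | (5S)-5-ethenyl-5-methyloxolan-2-one | C=C[C@]1(C)CCC(=O)O1 | intermediate
12 | secondary ozonide of 11 (1,2,4-trioxolane, epimers at the ring CH, not isolated) | O1COOC1[C@]2(C)CCC(=O)O2 | intermediate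
13 | (2S)-2-methyl-5-oxooxolane-2-carbaldehyde (fragment B) | O=C[C@]1(C)CCC(=O)O1 | intermediate
14 | {(3S)-3-methyl-3-[(triethylsilyl)oxy]pent-4-en-1-yl}chromium dichloride (solvated, not isolated) | C=C[C@@](C)(O[Si](CC)(CC)CC)CC[Cr](Cl)Cl | intermediate
15 | (5S)-5-{(1R,4S)-1-hydroxy-4-methyl-4-[(triethylsilyl)oxy]hex-5-en-1-yl}-5-methyloxolan-2-one | C=C[C@@](C)(O[Si](CC)(CC)CC)CC[C@@H](O)[C@]1(C)CCC(=O)O1 | intermediate
16 | (5S)-5-[(1R,4S)-1,4-dihydroxy-4-methylhex-5-en-1-yl]-5-methyloxolan-2-one | C=C[C@@](C)(O)CC[C@@H](O)[C@]1(C)CCC(=O)O1 | intermediate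
17 | furan-3-carbaldehyde | O=Cc1ccoc1 | starting material
18 | 3-ethenylfuran | C=Cc1ccoc1 | intermediate
19 | pent-1-en-4-yne | C=CCC#C | starting material
20 | dimethyl[(1E)-2-methylpenta-1,4-dien-1-yl]alumane (not isolated) | C=CC/C(C)=C/[Al](C)C | intermediate
21 | (1E)-1-iodo-2-methylpenta-1,4-diene | C=CC/C(C)=C/I | intermediate
22 | 9-[2-(furan-3-yl)ethyl]-9-borabicyclo[3.3.1]nonane (not isolated) | C1CC2CCCC(C1)B2CCc1ccoc1 | intermediate
23 | 3-[(3E)-4-methylhepta-3,6-dien-1-yl]furan | C=CC/C(C)=C/CCc1ccoc1 | intermediate
24 | (5S)-5-[(1R,4S,5E,8E)-11-(furan-3-yl)-1,4-dihydroxy-4,8-dimethylundeca-5,8-dien-1-yl]-5-methyloxolan-2-one | C/C(=C\CCc1ccoc1)C/C=C/[C@@](C)(O)CC[C@@H](O)[C@]1(C)CCC(=O)O1 | target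

Total step count: 15. Longest linear sequence: 11 steps (steps 1 to 6, 8 to 11 and 15).

Steps most likely to fail

Step 10. The facial selectivity at the α-quaternary aldehyde may erode. The C5 methyl group and the ring methylene C4 differ only modestly in size, and any chelation of trivalent chromium by O1 would favour the wrong face. The fallback replaces substrate control by catalyst control.
- It sets out from 15 obtained as a mixture of C1' epimers.
- Dess–Martin oxidation gives the ketone (5S)-5-methyl-5-{(4S)-4-methyl-4-[(triethylsilyl)oxy]hex-5-enoyl}oxolan-2-one F1.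
- A Corey–Bakshi–Shibata reduction follows, with (S)-Me-CBS oxazaborolidine and catecholborane in toluene at −78 °C. The catalyst tells the quaternary C5 from the C2' methylene and should deliver hydride to the face that gives 1'R. Catecholborane at this temperature spares the vinyl group.
- It comes back to the route at 15.

Step 15. Self-metathesis and double-bond migration of the skipped diene 23 may outrun the slow cross-metathesis at the hindered carbinol. The fallback takes the skipped diene out of the metathesis and forms the C6'–C7' bond by cross-coupling. It sets out from 16 and 22.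
- Cross-metathesis of 16 with vinylboronic acid pinacol ester gives the (E)-alkenylboronate F2.
- In parallel, carboalumination–iodination of propargyl alcohol gives (2E)-3-iodo-2-methylprop-2-en-1-ol F3.
- F3 is coupled with borane 22 (PdCl2(dppf), aq NaOH, THF) to give (2E)-5-(furan-3-yl)-2-methylpent-2-en-1-ol F4.
- Methyl chloroformate and pyridine convert F4 into the allylic methyl carbonate F5.
- A palladium-catalysed allyl–alkenyl Suzuki–Miyaura coupling of F2 with F5 (Pd(PPh3)4, THF, 50 °C, no added base) should join the less hindered allyl terminus to the alkenyl carbon with retention of both alkene geometries. It comes back to the route at 24.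

Step 5. Ozone may begin to attack the vinyl group before the trisubstituted alkene is fully consumed. The fallback replaces ozonolysis by electrophilic epoxidation and glycol-type cleavage.
- It sets out from 5.
- mCPBA (1 equiv, NaHCO3, CH2Cl2, 0 °C) epoxidises only the electron-rich trisubstituted alkene to the 6,7-epoxide F6.
- H5IO6 in THF–H2O at 0 °C cleaves F6, and the sequence comes back to the route at 7.

Further compounds
F1 | step 10 | (5S)-5-methyl-5-{(4S)-4-methyl-4-[(triethylsilyl)oxy]hex-5-enoyl}oxolan-2-one | C=C[C@@](C)(O[Si](CC)(CC)CC)CCC(=O)[C@]1(C)CCC(=O)O1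
F2 | step 15 | (5S)-5-[(1R,4S,5E)-1,4-dihydroxy-4-methyl-6-(4,4,5,5-tetramethyl-1,3,2-dioxaborolan-2-yl)hex-5-en-1-yl]-5-methyloxolan-2-one | CC1(C)OB(/C=C/[C@@](C)(O)CC[C@@H](O)[C@]2(C)CCC(=O)O2)OC1(C)C
F3 | step 15 | (2E)-3-iodo-2-methylprop-2-en-1-ol | OC/C(C)=C/I
F4 | step 15 | (2E)-5-(furan-3-yl)-2-methylpent-2-en-1-ol | OC/C(C)=C/CCc1ccoc1
F5 | step 15 | (2E)-5-(furan-3-yl)-2-methylpent-2-en-1-yl methyl carbonate | COC(=O)OC/C(C)=C/CCc1ccoc1
F6 | step 5 | triethyl{[(3S)-5-(3,3-dimethyloxiran-2-yl)-3-methylpent-1-en-3-yl]oxy}silane (epimers at the epoxide CH) | C=C[C@@](C)(O[Si](CC)(CC)CC)CCC1OC1(C)C
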